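A flask cannot hold a left-handed excess at rest: mirror-image products have equal energy, so the excess is a matter of time (kinetic against thermodynamic control), and I set two times against each other, the run time and the half-life τ of the gap between the products.

| setting | maple | cedar | oak | spring | autumn |
|---|---|---|---|---|---|
| left-handed substrate | 0.41 M | 0.41 M | 0.41 M | 0.41 M | 0.41 M |
| right-handed substrate | 0.41 M | 0.41 M | 0.41 M | 0.41 M | 0.41 M |
| coupling partner | 2 equiv | 2 equiv | 4 equiv | 2.00 equiv | 2.00 equiv |
| free catalyst | 2.5 mol% | 10 mol% | 5 mol% | 5 mol% | 5 mol% |
| temperature | 68 °C | 84 °C | 68 °C | 60 °C | 90 °C |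
| remark | run made earlier | run made earlier | run made earlier |  |  |
| time |  |  |  | 20 h | 20 h |

- the flask that comes out highest in excess of left-handed product over right-handed product, or "all alike" when all lie within 1.5 percentage points (spring / autumn / all alike)
- excess of left-handed product over right-handed product at the end, spring
- excess of left-handed product over right-handed product at the end, autumn

- free catalyst is single-handed; left-handed substrate and right-handed substrate are mirror images of each other, charged as a racemate, each of them at the stated concentration
- an excess is the difference of the two amounts in percent of their sum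
- an excess is below zero if the other one leads

| run | time / h | left-handed product / % | right-handed product / % |
|---|---|---|---|
| maple | 1.33 | 5 | 0 |
| maple | 2.00 | 12 | 6 |
| maple | 3.00 | 11 | 7 |
| maple | 5.00 | 16 | 10 |
| maple | 6.00 | 18 | 10 |
| maple | 10.0 | 20 | 16 |
| maple | 15.0 | 21 | 18 |
| cedar | 0.250 | 10 | 3 |
| cedar | 0.833 | 22 | 14 |
| cedar | 1.50 | 32 | 18 |
| cedar | 2.00 | 30 | 21 |
| cedar | 3.00 | 30 | 29 |
| cedar | 4.00 | 35 | 29 |
| cedar | 5.00 | 33 | 31 |
| oak | 1.33 | 15 | 7 |
| oak | 4.00 | 33 | 20 |
| oak | 8.00 | 37 | 32 |
| oak | 12.0 | 44 | 39 |
| oak | 15.0 | 41 | 45 |

(each reading ± 2 percentage points)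

I work with the fraction of the gap left, not with product made. In cedar the left-handed product goes only from 32% to 33% while the gap shrinks from 14 percentage points to 2 points, which I read as τ = 1.25 h at 84 °C. Maple, read the same way from 6.00 h to 15.0 h, gives 6.36 h at 68 °C, and both readings are rough, given a scatter of 2 points. Taking ln τ as straight in temperature, I get 14.4 h at 60 °C and 0.677 h at 90 °C. Spring then lasts 1.39 half-lives and autumn 29.6, and this count N, the run time over τ, gives the share of an early gap that survives: one half to the power N. For spring that share is 38.1%, and oak's first excess of 36.4%, read from a single early pair of readings, multiplied by that share gives 13.9%, which I hold as my rough estimate for spring and not as a bound. For autumn hardly any survives, so I expect an excess near zero.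

The forecast names spring, with 18% there and 0.5% in autumn, holding that “the catalyst cannot bias the equilibrium”.

The flask gives 15.6% in spring and 0% in autumn, with spring highest, and these steps stand behind it:

    coupling partner + free catalyst + left-handed substrate → free catalyst + left-handed product (k = 0.742 M⁻² min⁻¹, Ea = 65.0 kJ mol⁻¹)
    free catalyst → spent catalyst (k = 0.00147 min⁻¹, Ea = 112 kJ mol⁻¹)
    coupling partner + free catalyst + right-handed substrate → free catalyst + right-handed product (k = 0.290 M⁻² min⁻¹, Ea = 61.0 kJ mol⁻¹)
    coupling partner → decomposed reagent (k = 0.00471 min⁻¹, Ea = 129 kJ mol⁻¹)
    left-handed product ⇌ right-handed product (k = 0.00640 min⁻¹, Ea = 105 kJ mol⁻¹)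
    (constants at 90 °C)

Spring ends higher than my rough estimate, still carrying an excess after my 1.39 half-lives, while autumn shows none after my 29.6. The neighbouring autumn flask with 12 mol% of free catalyst keeps the temperature and the time, and the relaxation step above carries no catalyst, so N stays 29.6. It ends at 0%, with 33.7% of left-handed product and 33.7% of right-handed product, against 25.4% and 25.4% in autumn. More catalyst gave more product but no excess, and left-handed substrate stands at 8.11% and right-handed substrate at 24.6%.

The readings come from a simulation for an exercise.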